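**Retrosynthetic overview**
1. Target 6 is disconnected at the pyranone O1–C2 bond (C–O) together with the C2=C3 unsaturation. This leads back to dihydrochalcone 3, which already carries the 4-hydroxybenzyl group on ring A.
2. The closure must use the ring A hydroxyl that sits next to the benzyl group; the catalyst makes this choice in the C–O forming step.
3. Compound 3 is disconnected at the ArCH2–ring A bond (Friedel–Crafts) to phloretin 1 and 4-hydroxybenzyl alcohol 2. Ring A of 1 is symmetric, so only one mono-benzyl product is possible.
4. Ring order: rings A and B and the benzyl arene are bought; ring C (the pyranone) is the only ring formed, and it is formed last.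

Assumption: the target SMILES contains no stereocentre or stereogenic axis, so the compound is achiral and no enantiocontrol is needed.

**Step 1**
Reactants: 1 phloretin [3-(4-hydroxyphenyl)-1-(2,4,6-trihydroxyphenyl)propan-1-one]; 2 4-hydroxybenzyl alcohol
Product: 3 3-(4-hydroxyphenyl)-1-[2,4,6-trihydroxy-3-(4-hydroxybenzyl)phenyl]propan-1-one
Conditions: TsOH·H2O (5 mol %), 1,4-dioxane, 60 °C; 2 added over 4 h to 1 (2.5 equiv, excess recovered)
Reagents that add atoms: none
Why: Acid ionises 2 to the 4-hydroxybenzyl cation (para-quinone methide), which undergoes Friedel–Crafts alkylation at the equivalent C3'/C5' positions of the phloroglucinol ring A, far more nucleophilic than ring B; excess 1 and slow addition suppress double benzylation and self-condensation of 2, and no stereocentre is formed.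

**Step 2**
Reactants: 3 3-(4-hydroxyphenyl)-1-[2,4,6-trihydroxy-3-(4-hydroxybenzyl)phenyl]propan-1-one
Product: 6 5,7-dihydroxy-8-(4-hydroxybenzyl)-2-(4-hydroxyphenyl)-4H-chromen-4-one, via chalcone 4 (not isolated), via flavanone 5 (not isolated)
Conditions: Pd(O2CCF3)2 (10 mol %), neocuproine (2,9-dimethyl-1,10-phenanthroline, 12 mol %), O2 (1 atm), DMSO, 80 °C
Reagents that add atoms: none
Why: Proposed new method: a catalyst-controlled, regioselective aerobic dehydrogenative oxa-cyclisation of an unprotected, unsymmetrical 2',6'-dihydroxydihydrochalcone. The cationic (neocuproine)Pd fragment (divalent palladium) binds 3 as a six-membered phenoxide/carbonyl O,O-chelate. In such chelates the substituent ortho to the bound phenoxide lies in the coordination plane and points at the ligand cis to that oxygen, where it meets a 2-methyl group of neocuproine. Chelation is therefore expected at the C6' oxygen (flanked by H) and not at the C2' oxygen (flanked by the benzyl group). Phenoxide-directed α-palladation and β-hydride elimination give chalcone 4, still chelated; the carbonyl is locked syn to O6', so the enone is held next to the free 2'-OH. That hydroxyl adds in a Lewis-acid-activated 6-endo oxa-Michael reaction and forms the O1–C2 bond beside the benzyl-bearing carbon (flavanone 5, racemic at C2). A second chelate-directed dehydrogenation (C3 palladation, β-hydride from C2) gives flavone 6, which cannot ring-open. Any 6-benzyl flavanone from background cyclisation has the hindered 5-OH, should be dehydrogenated more slowly and can return through retro-oxa-Michael opening. O2 reoxidises zerovalent palladium. The closest known reaction type is the palladium-catalysed aerobic α,β-dehydrogenation of ketones and oxidative cyclisation of 2'-hydroxydihydrochalcones to flavones, shown only for substrates with a single ortho hydroxyl. The transient C2 stereocentre of 5 is planarised, so no stereocentre remains.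

**Compound list**
1 | phloretin, 3-(4-hydroxyphenyl)-1-(2,4,6-trihydroxyphenyl)propan-1-one | O=C(CCc1ccc(O)cc1)c1c(O)cc(O)cc1O | starting material
2 | 4-hydroxybenzyl alcohol | OCc1ccc(O)cc1 | starting material
3 | 3-(4-hydroxyphenyl)-1-[2,4,6-trihydroxy-3-(4-hydroxybenzyl)phenyl]propan-1-one | O=C(CCc1ccc(O)cc1)c1c(O)cc(O)c(Cc2ccc(O)cc2)c1O | intermediate
4 | chalcone formed in the flask, (E)-3-(4-hydroxyphenyl)-1-[2,4,6-trihydroxy-3-(4-hydroxybenzyl)phenyl]prop-2-en-1-one | O=C(/C=C/c1ccc(O)cc1)c1c(O)cc(O)c(Cc2ccc(O)cc2)c1O | intermediate
5 | flavanone formed in the flask, racemic 5,7-dihydroxy-8-(4-hydroxybenzyl)-2-(4-hydroxyphenyl)chroman-4-one | O=C1CC(c2ccc(O)cc2)Oc2c(Cc3ccc(O)cc3)c(O)cc(O)c12 | intermediate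
6 | 5,7-dihydroxy-8-(4-hydroxybenzyl)-2-(4-hydroxyphenyl)-4H-chromen-4-one (achiral) | O=c1cc(-c2ccc(O)cc2)oc2c(Cc3ccc(O)cc3)c(O)cc(O)c12 | target

**Step count and risks**
Total step count: 2. Longest linear sequence: 2 steps. The route has only two steps, so both are ranked.

Most likely to fail: step 2, the proposed new method. The risks are uncatalysed oxa-Michael closure of chalcone 4 through the unhindered hydroxyl (giving the 6-benzyl isomer), oxidation of the free phenols or of the diarylmethane CH2, and loss of catalyst to the many phenoxide donors. The fallback uses known chemistry and replaces catalyst control by covalent blocking. It sets out from 3. Benzyl bromide (4.2 equiv) and K2CO3 in acetone at reflux etherify every phenol except the chelated 2'-hydroxyl flanked by the acyl and C-benzyl groups, the usual outcome of partial alkylation of 3-C-alkyl phloroacylphenones. This gives 1-[4,6-bis(benzyloxy)-2-hydroxy-3-(4-benzyloxybenzyl)phenyl]-3-(4-benzyloxyphenyl)propan-1-one F2. I2 (cat.) in DMSO at 130 °C then dehydrogenates and cyclises through the only free hydroxyl to 5,7-bis(benzyloxy)-8-(4-benzyloxybenzyl)-2-(4-benzyloxyphenyl)-4H-chromen-4-one F3. Hydrogenolysis (H2, 1 atm, 10% Pd/C, EtOAc/MeOH, rt) removes the four O-benzyl groups and comes back to the route at 6.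

Second: step 1. The risks are double benzylation of ring A and self-condensation of 2 to oligomeric diarylmethanes. The fallback reverses the order of the two C–C bond formations. It sets out from 2, which is added slowly to a fivefold excess of benzene-1,3,5-triol (TsOH·H2O cat., 1,4-dioxane, 60 °C) to give 2-(4-hydroxybenzyl)benzene-1,3,5-triol F1. Friedel–Crafts acylation of F1 with 3-(4-hydroxyphenyl)propanoic acid in BF3·OEt2 at 80 °C places the side chain on one of the two equivalent free ring positions and comes back to the route at 3.

**Further compounds**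
F1 | step 1 | 2-(4-hydroxybenzyl)benzene-1,3,5-triol | Oc1ccc(Cc2c(O)cc(O)cc2O)cc1
F2 | step 2 | 1-[4,6-bis(benzyloxy)-2-hydroxy-3-(4-benzyloxybenzyl)phenyl]-3-(4-benzyloxyphenyl)propan-1-one | O=C(CCc1ccc(OCc2ccccc2)cc1)c1c(OCc2ccccc2)cc(OCc2ccccc2)c(Cc2ccc(OCc3ccccc3)cc2)c1O
F3 | step 2 | 5,7-bis(benzyloxy)-8-(4-benzyloxybenzyl)-2-(4-benzyloxyphenyl)-4H-chromen-4-one | O=c1cc(-c2ccc(OCc3ccccc3)cc2)oc2c(Cc3ccc(OCc4ccccc4)cc3)c(OCc3ccccc3)cc(OCc3ccccc3)c12
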